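The numbers in the tables are calculated for an exercise, noise included.

I carry one ratio through this flask: of what is not yet product, the share standing as intermediate.

in all of them: starting material 48 mM; free catalyst 48 µM; second catalyst 0.14 mM

| charge | partner | remark | time |
|---|---|---|---|
| north-east | 17 mM | run made earlier |  |
| flask | 33.6 mM |  | 2.0 h |

north-east run (percent of the starting material charged)

| time / min | product / % | intermediate / % |
|---|---|---|
| 5.00 | 2.2 | 19.7 |
| 10.0 | 7.2 | 24.3 |
| 15.0 | 11.0 | 24.1 |
| 20.0 | 14.7 | 25.6 |
| 25.0 | 16.5 | 24.7 |

(each reading ± 0.5 percentage points)

- candidate steps: starting material + free catalyst <-> free catalyst + intermediate; partner + second catalyst + intermediate -> second catalyst + product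

* concentration of product at 2.0 h, in mM
* concentration of intermediate at 2.0 h, in mM
* concentration of starting material at 2.0 h, in mM

The north-east run gives that standing share as 0.296 at 25.0 min, a reading with its scatter. From 10.0 min on, its intermediate reads between 24.1% and 25.6%, which I read as a pre-equilibrium, so for the flask I take c(intermediate) as the share times what is not yet product. I assume first order in partner and in intermediate; the fall of partner in that run then reads 0.00237 /mM/min.

Which numbers must be good? The partner charge must: in the flask partner is the limiting reagent, its 33.6 mM below the 48 mM of starting material, and product follows it mole for mole. I give free catalyst little weight, since the north-east plateau stands by 10.0 min, far shorter than 2.0 h. Second catalyst is charged as in the north-east run, so it stays inside my constant. The share and the constant enter through x, the constant times mean intermediate times time.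

Holding intermediate at the share of the whole charge gives x = 4.05 and product 33.0 mM. Going round again, with mean product at half of that, gives x = 2.65 and product 31.2 mM. A fractional error in the share or the constant now reaches product multiplied by x over (exp x minus one), 0.201. By my reckoning c(intermediate) is 4.96 mM and c(starting material) 11.8 mM.

The forecast says c(product) 29.9 mM, c(intermediate) 5.7 mM and c(starting material) 12.4 mM, with less product than mine, and states: “This assumes the order in partner stays first at higher concentration”.

The flask gives c(product) 30.0 mM, c(intermediate) 5.65 mM and c(starting material) 12.4 mM, within the forecast's margins.

    starting material + free catalyst ⇌ free catalyst + intermediate (K = 0.480, k = 82000 /M/h)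
    partner + second catalyst + intermediate → second catalyst + product (k = 1.10 × 10⁶ /M²/h)

At 2.00 h the flask has 11% of its partner left. The share times what is not yet product gives 5.33 mM of intermediate in this flask, against 5.65 mM. In the same flask read at 8.0 h, with c(product) 33.6 mM, the share gives 4.26 mM, less than the 4.68 mM that stands there.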